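**Retrosynthetic overview**
1. Endgame: the C15 aldehyde comes from allylic oxidation of a C4 isopropenyl group; the O6 angelate and O9 (R)-2-methylbutanoate are put on an α-methylene lactone diol derivative.
2. Ring B (C7, C11, C12, O8, C8): C7–C11 by alkylation of a C8 ketone enolate, O8 by an O6-directed anti reduction, then lactonisation and C13 methylenation.
3. The C10 vinyl and C4 isopropenyl groups come from the C10 ester and C5 acetyl group of a cycloadduct.
4. Ring A (C10, C5, C6, C7, C8, C9) comes from a catalytic asymmetric endo [4+2] cycloaddition of a 1-PMB-oxy-3,4-bis(silyloxy) diene (C6–C9) with methyl (E)-2-methyl-4-oxopent-2-enoate (C5, C10), forming C5–C6 and C9–C10. The strategy rests on the contiguous centres C5, C6, C9 and C10 of ring A, which hold C4, O6, O9 and the C14 methyl on one face.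
5. Ring order: ring A first (step 6), ring B second (step 14).

Key step: step 6

**Remarks and assumptions**
- Target numbering is used throughout. The "lower face" of ring A carries the C14 methyl, C4, O6 and O9; the "upper face" carries the vinyl group (or its precursor), C11 and O8.
- O9 is carried as a silyl ether, not as a carboxylic ester, because an ester there would not survive the hydride reduction (step 8) that turns the C10 ester into the vinyl group.
- Assumption: the acetyl enone is taken to bind the oxazaborolidinium like simple enones (s-trans, α-C–H···O contact); of the two mirror-image prolinol-derived catalysts, the one that furnishes the enantiomer drawn is used.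
- The 2-methylbutanoyl stereocentre in the target SMILES is (R), so (R)-2-methylbutanoic acid is used.

**Route**

Step 1
Reactants: 1 (E)-4-methoxybut-3-en-2-one; 2 4-methoxybenzyl alcohol
Product: 3 (E)-4-(4-methoxybenzyloxy)but-3-en-2-one
Conditions: PPTS (cat.), toluene, 70 °C, reduced pressure (MeOH removed)
Reagents that add atoms: none
Why: Acid-catalysed alkoxy exchange (addition–elimination) on the vinylogous ester is driven by removal of methanol and should keep the more stable (E)-geometry.

Step 2
Reactants: 3 (E)-4-(4-methoxybenzyloxy)but-3-en-2-one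
Product: 4 (E)-2-(tert-butyldimethylsilyloxy)-4-(4-methoxybenzyloxy)buta-1,3-diene
Conditions: TBSOTf, Et3N, Et2O, 0 °C
Reagents that add atoms: tert-butyldimethylsilyl triflate, CC(C)(C)[Si](C)(C)OS(=O)(=O)C(F)(F)F
Why: Silyl enol ether formation by soft enolisation of the only enolisable position (the methyl ketone) gives the cross-conjugated 2-silyloxy diene.

Step 3
Reactants: 4 (E)-2-(tert-butyldimethylsilyloxy)-4-(4-methoxybenzyloxy)buta-1,3-diene
Product: 6 (E)-1-(tert-butyldimethylsilyloxy)-4-(4-methoxybenzyloxy)but-3-en-2-one, via silyloxy oxirane 5 (not isolated)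
Conditions: mCPBA, NaHCO3, CH2Cl2, −20 → 0 °C
Reagents that add atoms: mCPBA, OOC(=O)c1cccc(Cl)c1
Why: Rubottom oxidation: the terminal silyl enol ether carbon is the most nucleophilic site of the diene, and its epoxide opens with 1,4-silyl migration to the α′-silyloxy enone (any desilylated α′-hydroxy enone is re-silylated in step 4).

Step 4
Reactants: 6 (E)-1-(tert-butyldimethylsilyloxy)-4-(4-methoxybenzyloxy)but-3-en-2-one
Product: 7 (1E,3Z)-3,4-bis(tert-butyldimethylsilyloxy)-1-(4-methoxybenzyloxy)buta-1,3-diene
Conditions: TBSOTf, Et3N, Et2O, −78 → 0 °C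
Reagents that add atoms: tert-butyldimethylsilyl triflate, CC(C)(C)[Si](C)(C)OS(=O)(=O)C(F)(F)F
Why: Silyl enol ether formation at the only α-CH2 should favour the (Z)-enol ether (4-silyloxy group anti to the vinyl carbon, the less strained isomer), and only this isomer can adopt the s-cis geometry needed in step 6, so a minor (3E)-isomer would stay unreacted.

Step 5
Reactants: 8 methylglyoxal (40% aqueous); 9 methyl 2-(triphenylphosphoranylidene)propanoate
Product: 10 methyl (E)-2-methyl-4-oxopent-2-enoate
Conditions: CH2Cl2/H2O, 0 → 23 °C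
Reagents that add atoms: none
Why: Wittig olefination at the aldehyde carbonyl (more electrophilic than the ketone) with the α-branched stabilised ylide should give the (E)-alkene with the ester trans to the acetyl group.

Step 6
Reactants: 7 (1E,3Z)-3,4-bis(tert-butyldimethylsilyloxy)-1-(4-methoxybenzyloxy)buta-1,3-diene; 10 methyl (E)-2-methyl-4-oxopent-2-enoate
Product: 11 ring A cycloadduct (C7=C8 TBS enol ether; 9-OTBS; 6-OPMB; 5-acetyl; 10-methyl; 10-CO2Me)
Conditions: 3,3-diphenyl-1-(o-tolyl)tetrahydro-1H,3H-pyrrolo[1,2-c][1,3,2]oxazaborole (from α,α-diphenylprolinol and o-tolylboronic acid, 20 mol%; whichever enantiomer leads to 11 as drawn), HN(SO2CF3)2 (18 mol%), CH2Cl2, −78 → −40 °C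
Reagents that add atoms: none
Why: The oxazaborolidinium ion binds the acetyl oxygen of 10 and the diene adds in a concerted but asynchronous, normal-electron-demand [4+2] cycloaddition in which the silyl enol ether terminus C9 bonds to C10, the carbon β to the activated ketone, ahead of C6–C5 closure; the closest known reaction type is the oxazaborolidinium-catalysed Diels–Alder reaction of silyloxy dienes with enones, of which trisubstituted dienophiles carrying two acceptors are the demanding end. Ring A is closed by intermolecular six-membered annulation, suprafacial on both partners. C6 and C9 should come out cis because both oxygens of the (1E,3Z)-diene point outward, C5 and C10 should carry acetyl and methyl cis because the (E)-alkene geometry is retained, and the endo position of the catalyst-bound acetyl group (ester exo) should place C4, O6, O9 and the methyl on one face. The absolute configuration of all four centres is set by the catalyst, which shields one face of the bound enone. The step needs regioselectivity (secured by the matched polarisation of the 3-silyloxy/1-alkoxy diene and the ketone), endo selectivity (secured by the coordinated acetyl group) and face selectivity (secured by the catalyst, with the ester as second acceptor supplying enough reactivity at low temperature to outrun uncatalysed addition).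

Step 7
Reactants: 11 ring A cycloadduct
Product: 12 isopropenyl ester (C5 acetyl replaced by C(CH3)=CH2)
Conditions: Cp2Ti(μ-CH2)(μ-Cl)AlMe2 (Tebbe reagent, 1.3 equiv), pyridine (cat.), THF, −40 → 0 °C
Reagents that add atoms: Tebbe reagent (written as titanocene methylidene·Me2AlCl), C=[Ti](C1C=CC=C1)C1C=CC=C1.C[Al](C)Cl
Why: Tebbe methylenation is non-basic, so the β-alkoxy ketone is neither epimerised at C5 nor eliminated, and at low temperature the ketone reacts ahead of the hindered α-quaternary methyl ester.

Step 8
Reactants: 12 isopropenyl ester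
Product: 13 C10 hydroxymethyl compound
Conditions: iBu2AlH (3 equiv), CH2Cl2, −78 → 0 °C; aq. KNaC4H4O6
Reagents that add atoms: none
Why: Hydride reduction of the only carbonyl group left gives the neopentyl primary alcohol while silyl enol ether, silyl ether and PMB ether are inert.

Step 9
Reactants: 13 C10 hydroxymethyl compound
Product: 14 C10 aldehyde
Conditions: Dess–Martin periodinane, pyridine, CH2Cl2, 0 → 23 °C
Reagents that add atoms: none
Why: Buffered Dess–Martin oxidation of a primary alcohol to a non-enolisable aldehyde should leave the silyl enol ether untouched.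

Step 10
Reactants: 14 C10 aldehyde
Product: 15 C10 vinyl C4 isopropenyl silyl enol ether
Conditions: Ph3PCH3Br, KN(SiMe3)2, THF, 0 → 23 °C
Reagents that add atoms: methyltriphenylphosphonium bromide, C[P+](c1ccccc1)(c1ccccc1)c1ccccc1.[Br-]
Why: Wittig methylenation of an aldehyde without α-hydrogen, in a molecule that now has no base-sensitive carbonyl group, installs the C1=C2 vinyl group.

Step 11
Reactants: 15 C10 vinyl C4 isopropenyl silyl enol ether
Product: 16 C8 ketone (9-OTBS; 6-OPMB)
Conditions: Bu4NF (1.05 equiv), AcOH (1.5 equiv), THF, −40 → −20 °C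
Reagents that add atoms: none
Why: Buffered fluoride cleaves the enol silyl ether far faster than the secondary alkyl silyl ether, and the acetic acid protonates the enolate at C7 (a CH2, no stereocentre) before the C6 PMB-oxy group can be eliminated.

Step 12
Reactants: 16 C8 ketone; 17 ethyl iodoacetate
Product: 19 C7 ethoxycarbonylmethyl ketone, via lithium C7=C8 enolate 18 (not isolated)
Conditions: LiN(iPr)2, THF, −78 °C; then ICH2CO2Et, DMPU, −78 → −60 °C
Reagents that add atoms: none
Why: Kinetic enolate alkylation: deprotonation occurs at the C7 methylene rather than the hindered C9 methine, and the reactive iodoacetate should attack the half-chair enolate on the upper face, anti to the adjacent C6 PMB-oxy group, setting C7 with C11 trans to O6.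

Step 13
Reactants: 19 C7 ethoxycarbonylmethyl ketone
Product: 20 6-hydroxy C8 ketone
Conditions: DDQ, CH2Cl2/pH 7 buffer, 0 °C
Reagents that add atoms: none
Why: Oxidative PMB ether cleavage under neutral, buffered conditions frees O6 without retro-aldol cleavage or dehydration of the β-hydroxy ketone.

Step 14
Reactants: 20 6-hydroxy C8 ketone
Product: 22 cis-fused γ-lactone (ring B closed; 6-OH; 9-OTBS), via anti diol ester 21 (not isolated)
Conditions: Me4NBH(OAc)3, MeCN/AcOH, −30 °C; then CSA (cat.), CH2Cl2, 23 °C
Reagents that add atoms: none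
Why: Evans–Saksena reduction: the O6-bound acetoxyborohydride delivers hydride intramolecularly to the lower face of C8, which sets O8 on the upper face (1,3-anti to O6), and only O8 is cis to the C7 acetate arm, so lactonisation should close the cis-fused ring B and leave O6 free.

Step 15
Reactants: 22 cis-fused γ-lactone
Product: 26 α-methylene lactone (6-OH; 9-OTBS), via dilithium alkoxide enolate 23 (not isolated), via Mannich base 24 (not isolated), via trimethylammonium iodide 25 (not isolated)
Conditions: LiN(iPr)2 (2.3 equiv), THF, −78 °C; CH2=NMe2+ I−, −78 → 23 °C; then MeI, MeOH; then NaHCO3 (aq), CH2Cl2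
Reagents that add atoms: Eschenmoser's salt, C=[N+](C)C.[I-]
Why: Eschenmoser methylenation: the lactone enolate (the only enolisable position) is aminomethylated at C11, and quaternisation followed by mild base eliminates trimethylamine to give the exocyclic C11=C13 alkene.

Step 16
Reactants: 26 α-methylene lactone; 27 angelic acid
Product: 28 6-O-angelate (9-OTBS)
Conditions: 2,4,6-Cl3C6H2COCl, Et3N, toluene, 23 °C; then 26, 75 °C
Reagents that add atoms: none
Why: Yamaguchi esterification through the mixed anhydride, run without a nucleophilic pyridine catalyst, is the standard way to acylate a hindered secondary alcohol with angelic acid while keeping the (Z)-geometry.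

Step 17
Reactants: 28 6-O-angelate (9-OTBS)
Product: 29 6-O-angelate 9-ol
Conditions: HF·pyridine, pyridine, THF, 0 → 23 °C
Reagents that add atoms: none
Why: Fluoride-mediated silyl ether cleavage under mildly acidic conditions should leave the angelate, the lactone and the Michael acceptors intact.

Step 18
Reactants: 29 6-O-angelate 9-ol; 30 (R)-2-methylbutanoic acid
Product: 31 6-O-angelate 9-O-(R)-2-methylbutanoate (C4 isopropenyl)
Conditions: DCC, DMAP, CH2Cl2, 0 → 23 °C
Reagents that add atoms: none
Why: Steglich esterification with the free acid avoids ketene formation, so the α-stereocentre of the acyl group should be retained.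

Step 19
Reactants: 31 6-O-angelate 9-O-(R)-2-methylbutanoate
Product: 32 C15 allylic alcohol
Conditions: SeO2 (0.5 equiv), t-BuOOH, CH2Cl2, 23 °C
Reagents that add atoms: selenium dioxide (oxygen carrier), O=[Se]=O; tert-butyl hydroperoxide (terminal oxidant), CC(C)(C)OO
Why: Riley-type allylic oxidation (ene reaction, then [2,3]-shift) should select the isopropenyl group, the only electron-rich alkene with allylic hydrogens, and its methyl over the hindered C5 methine, whose C–H lies near the alkene plane (the vinyl group has no allylic hydrogen; the angelate and methylene lactone are electron-poor).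

Step 20
Reactants: 32 C15 allylic alcohol
Product: 33 target CNP0295282.1
Conditions: MnO2, CH2Cl2, 23 °C
Reagents that add atoms: none
Why: MnO2 oxidises the allylic alcohol to the enal under neutral conditions, and any enal already formed in step 19 converges here.

**Compound list**
1 | (E)-4-methoxybut-3-en-2-one | CO/C=C/C(C)=O | starting material
2 | 4-methoxybenzyl alcohol | COc1ccc(CO)cc1 | starting material
3 | (E)-4-(4-methoxybenzyloxy)but-3-en-2-one | COc1ccc(CO/C=C/C(C)=O)cc1 | intermediate
4 | (E)-2-(tert-butyldimethylsilyloxy)-4-(4-methoxybenzyloxy)buta-1,3-diene | COc1ccc(CO/C=C/C(=C)O[Si](C)(C)C(C)(C)C)cc1 | intermediate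
5 | 2-(tert-butyldimethylsilyloxy)-2-[(E)-2-(4-methoxybenzyloxy)vinyl]oxirane (racemic, not isolated) | COc1ccc(CO/C=C/C2(CO2)O[Si](C)(C)C(C)(C)C)cc1 | intermediate
6 | (E)-1-(tert-butyldimethylsilyloxy)-4-(4-methoxybenzyloxy)but-3-en-2-one | COc1ccc(CO/C=C/C(=O)CO[Si](C)(C)C(C)(C)C)cc1 | intermediate
7 | (1E,3Z)-3,4-bis(tert-butyldimethylsilyloxy)-1-(4-methoxybenzyloxy)buta-1,3-diene | COc1ccc(CO/C=C/C(O[Si](C)(C)C(C)(C)C)=C/O[Si](C)(C)C(C)(C)C)cc1 | intermediate
8 | methylglyoxal | CC(=O)C=O | starting material
9 | methyl 2-(triphenylphosphoranylidene)propanoate | COC(=O)C(C)=P(c1ccccc1)(c1ccccc1)c1ccccc1 | starting material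
10 | methyl (E)-2-methyl-4-oxopent-2-enoate | COC(=O)/C(C)=C/C(C)=O | intermediate
11 | methyl 6-acetyl-2,3-bis(tert-butyldimethylsilyloxy)-5-(4-methoxybenzyloxy)-1-methylcyclohex-3-ene-1-carboxylate (ring C1–C6 = target C10, C9, C8, C7, C6, C5; methyl, 2-silyloxy, PMB-oxy and acetyl cis on the lower face, ester on the upper face) | COC(=O)[C@@]1(C)[C@H](C(C)=O)[C@H](OCc2ccc(OC)cc2)C=C(O[Si](C)(C)C(C)(C)C)[C@@H]1O[Si](C)(C)C(C)(C)C | intermediate
12 | as 11 with prop-1-en-2-yl at C5 in place of acetyl | COC(=O)[C@@]1(C)[C@H](C(C)=C)[C@H](OCc2ccc(OC)cc2)C=C(O[Si](C)(C)C(C)(C)C)[C@@H]1O[Si](C)(C)C(C)(C)C | intermediate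
13 | as 12 with CH2OH at C10 in place of CO2Me | OC[C@@]1(C)[C@H](C(C)=C)[C@H](OCc2ccc(OC)cc2)C=C(O[Si](C)(C)C(C)(C)C)[C@@H]1O[Si](C)(C)C(C)(C)C | intermediate
14 | as 12 with CHO at C10 | O=C[C@@]1(C)[C@H](C(C)=C)[C@H](OCc2ccc(OC)cc2)C=C(O[Si](C)(C)C(C)(C)C)[C@@H]1O[Si](C)(C)C(C)(C)C | intermediate
15 | ring A triene: C10 vinyl (upper) and methyl (lower), C5 isopropenyl, 6-OPMB, C7=C8 TBS enol ether, 9-OTBS | C=C[C@@]1(C)[C@H](C(C)=C)[C@H](OCc2ccc(OC)cc2)C=C(O[Si](C)(C)C(C)(C)C)[C@@H]1O[Si](C)(C)C(C)(C)C | intermediate
16 | C8 ketone of 15 (C7 methylene; 9-OTBS; 6-OPMB) | C=C[C@@]1(C)[C@H](C(C)=C)[C@H](OCc2ccc(OC)cc2)CC(=O)[C@@H]1O[Si](C)(C)C(C)(C)C | intermediate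
17 | ethyl iodoacetate | CCOC(=O)CI | starting material
18 | lithium C7=C8 enolate of 16 (not isolated) | C=C[C@@]1(C)[C@H](C(C)=C)[C@H](OCc2ccc(OC)cc2)C=C(O[Li])[C@@H]1O[Si](C)(C)C(C)(C)C | intermediate
19 | C8 ketone with CH2CO2Et at C7 on the upper face (trans to O6) | C=C[C@@]1(C)[C@H](C(C)=C)[C@H](OCc2ccc(OC)cc2)[C@@H](CC(=O)OCC)C(=O)[C@@H]1O[Si](C)(C)C(C)(C)C | intermediate
20 | as 19 with free 6-OH | C=C[C@@]1(C)[C@H](C(C)=C)[C@H](O)[C@@H](CC(=O)OCC)C(=O)[C@@H]1O[Si](C)(C)C(C)(C)C | intermediate
21 | 6,8-anti diol ester (8-OH on the upper face; not isolated) | C=C[C@@]1(C)[C@H](C(C)=C)[C@H](O)[C@@H](CC(=O)OCC)[C@@H](O)[C@@H]1O[Si](C)(C)C(C)(C)C | intermediate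
22 | cis-fused 8,12-lactone (ring B; 6-OH; 9-OTBS) | C=C[C@@]1(C)[C@H](C(C)=C)[C@H](O)[C@H]2CC(=O)O[C@H]2[C@@H]1O[Si](C)(C)C(C)(C)C | intermediate
23 | dilithium O6-alkoxide lactone enolate of 22 (not isolated) | C=C[C@@]1(C)[C@H](C(C)=C)[C@H](O[Li])[C@H]2C=C(O[Li])O[C@H]2[C@@H]1O[Si](C)(C)C(C)(C)C | intermediate
24 | C11 dimethylaminomethyl lactone (C11 epimers, not isolated) | C=C[C@@]1(C)[C@H](C(C)=C)[C@H](O)[C@H]2C(CN(C)C)C(=O)O[C@H]2[C@@H]1O[Si](C)(C)C(C)(C)C | intermediate
25 | trimethylammonium iodide of 24 (not isolated) | C=C[C@@]1(C)[C@H](C(C)=C)[C@H](O)[C@H]2C(C[N+](C)(C)C)C(=O)O[C@H]2[C@@H]1O[Si](C)(C)C(C)(C)C.[I-] | intermediate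
26 | α-methylene lactone (6-OH; 9-OTBS) | C=C[C@@]1(C)[C@H](C(C)=C)[C@H](O)[C@H]2C(=C)C(=O)O[C@H]2[C@@H]1O[Si](C)(C)C(C)(C)C | intermediate
27 | angelic acid, (Z)-2-methylbut-2-enoic acid | C/C=C(/C)C(=O)O | starting material
28 | 6-O-angelate of 26 | C=C[C@@]1(C)[C@H](C(C)=C)[C@H](OC(=O)/C(C)=C\C)[C@H]2C(=C)C(=O)O[C@H]2[C@@H]1O[Si](C)(C)C(C)(C)C | intermediate
29 | 6-O-angelate 9-ol | C=C[C@@]1(C)[C@H](C(C)=C)[C@H](OC(=O)/C(C)=C\C)[C@H]2C(=C)C(=O)O[C@H]2[C@@H]1O | intermediate
30 | (R)-2-methylbutanoic acid | CC[C@@H](C)C(=O)O | starting material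
31 | 6-O-angelate 9-O-(R)-2-methylbutanoate with C4 isopropenyl | C=C[C@@]1(C)[C@H](C(C)=C)[C@H](OC(=O)/C(C)=C\C)[C@H]2C(=C)C(=O)O[C@H]2[C@@H]1OC(=O)[C@H](C)CC | intermediate
32 | C15 allylic alcohol | C=C[C@@]1(C)[C@H](C(=C)CO)[C@H](OC(=O)/C(C)=C\C)[C@H]2C(=C)C(=O)O[C@H]2[C@@H]1OC(=O)[C@H](C)CC | intermediate
33 | CNP0295282.1 | C=C[C@@]1(C)[C@H](C(=C)C=O)[C@H](OC(=O)/C(C)=C\C)[C@H]2C(=C)C(=O)O[C@H]2[C@@H]1OC(=O)[C@H](C)CC | target

**Step count**
Total: 20 steps. Longest linear sequence: 19 steps (steps 1–4, then 6–20).

**Steps most likely to fail**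

1. Step 6. What may go wrong: slow bond formation between the oxygenated terminus C9 and the fully substituted C10; silyl transfer from the diene to the triflimide, which would give an achiral silyl Lewis acid and a racemic background reaction; a stepwise Michael-type path that erodes endo control; activation of the ester instead of the ketone (reversed regiochemistry); and poor face selectivity because the acetyl group and the cis β-methyl group cannot lie in one plane. Fallback: the formyl analogue is used as dienophile, since such catalysts bind 2-alkenals firmly through the formyl C–H and an aldehyde is the stronger activator. The fallback sets out from ylide 9 and diene 7 and comes back at 11. Ylide 9 and 2,2-dimethoxyacetaldehyde give methyl (E)-4,4-dimethoxy-2-methylbut-2-enoate F1, and aqueous acid frees methyl (E)-2-methyl-4-oxobut-2-enoate F2. Cycloaddition with 7 under the step 6 catalyst (from diphenylprolinol, its enantiomer selected afresh for the product drawn; enals are expected to expose the other face than enones) should give the C5 formyl cycloadduct F3 with the same regio- and endo sense. MeMgBr at −78 °C adds to the aldehyde only, giving the C5 1-hydroxyethyl cycloadduct F4 (carbinol epimers), and Dess–Martin oxidation returns 11.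

2. Step 12. What may go wrong: β-elimination of the C6 PMB-oxy group from the C7 enolate, proton exchange between product and enolate leading to dialkylation, or enolisation toward C9. Fallback: a route with no free enolate, setting out from silyl enol ether 15 and coming back at 19 (it replaces steps 11 and 12). Copper-catalysed cyclopropanation of 15 with ethyl diazoacetate (Cu(acac)2, benzene, 70 °C) should occur at the most electron-rich alkene and on the face opposite O6 and O9, giving the 2-silyloxycyclopropanecarboxylate F5. Et3N·3HF then opens the donor–acceptor ring between C8 and C11 and releases keto ester 19 with C11 on the upper face.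

3. Step 19. What may go wrong: competing abstraction of the C5 methine hydrogen (tertiary or transposed allylic alcohols), slow reaction of the hindered alkene, or oxidation at the angelate methyl groups on prolonged exposure. Fallback: a two-step chlorination–oxidation sequence, setting out from 31 and coming back at 33 (it replaces steps 19 and 20). Ene-type chlorination of the isopropenyl group with hypochlorous acid (Ca(OCl)2, CO2, CH2Cl2/H2O, 0 °C) gives the C15 allylic chloride F6. Oxidation with N-methylmorpholine N-oxide (KI cat., MeCN, 40 °C) then gives the enal 33 directly.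

**Further compounds**
F1 | step 6 | methyl (E)-4,4-dimethoxy-2-methylbut-2-enoate | COC(=O)/C(C)=C/C(OC)OC
F2 | step 6 | methyl (E)-2-methyl-4-oxobut-2-enoate | COC(=O)/C(C)=C/C=O
F3 | step 6 | C5 formyl cycloadduct (as 11 with CHO in place of acetyl) | COC(=O)[C@@]1(C)[C@H](C=O)[C@H](OCc2ccc(OC)cc2)C=C(O[Si](C)(C)C(C)(C)C)[C@@H]1O[Si](C)(C)C(C)(C)C
F4 | step 6 | C5 1-hydroxyethyl cycloadduct (carbinol epimers) | COC(=O)[C@@]1(C)[C@H](C(C)O)[C@H](OCc2ccc(OC)cc2)C=C(O[Si](C)(C)C(C)(C)C)[C@@H]1O[Si](C)(C)C(C)(C)C
F5 | step 12 | ethyl 2-silyloxycyclopropanecarboxylate fused at C7–C8 on the upper face (ester epimers at C11) | C=C[C@@]1(C)[C@H](C(C)=C)[C@H](OCc2ccc(OC)cc2)[C@H]2C(C(=O)OCC)[C@@]2(O[Si](C)(C)C(C)(C)C)[C@@H]1O[Si](C)(C)C(C)(C)C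
F6 | step 19 | C15 allylic chloride | C=C[C@@]1(C)[C@H](C(=C)CCl)[C@H](OC(=O)/C(C)=C\C)[C@H]2C(=C)C(=O)O[C@H]2[C@@H]1OC(=O)[C@H](C)CC
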